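**Retrosynthetic overview**
1. Target ⇒ cross-metathesis of core methacrylate 13 with (S)-alkenol 17 (from Cu-catalysed conjugate addition to methyl crotonate); the ester C–O bond comes from Mitsunobu inversion of alcohol 11.
2. 11 ⇒ ketone 9 (LiAlH4 reduces C=O and turns N-CO2Me into N-Me); 9 ⇒ dienone 7 by face-selective hydrogenation, which sets C4 and C4a from C7a.
3. 7 ⇒ dichloro-alkoxy-cyclopentanone 6 (Cr(II) reductive elimination, auxiliary released); key step: 6 ⇐ cyclobutanone 5 by one-carbon ring expansion with diazoethane (1,2-shift of C7a, bringing in C7 and its methyl).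
4. 5 ⇐ auxiliary-controlled dichloroketene [2+2] on the 4-alkoxy-1,2-dihydropyridine 4 (sets C7a); 4 ⇐ 4-chloro-3-methylpyridine 1.
5. Ring order: pyridine ring (bought) → fused cyclobutanone → cyclopentanone (ring expansion) → saturation to the piperidine.

The route is written for the auxiliary enantiomer that directs dichloroketene to the face of 4 that gives (7aR) (core numbering); both enantiomers of the alcohol are equally available.

Step 1
Reactants: 1 4-chloro-3-methylpyridine
Product: 2 3-methyl-4-[(trans-2-phenylcyclohexyl)oxy]pyridine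
Conditions: trans-2-phenylcyclohexanol (the enantiomer that delivers 5 in step 3), NaH, DMSO, 90 °C
Reagents that add atoms: trans-2-phenylcyclohexan-1-ol, OC1CCCCC1c1ccccc1
Why: SNAr by the sodium alkoxide at the activated 4-position of the pyridine installs the recoverable chiral ether that later steers the cycloaddition; no stereocentre is formed.

Step 2
Reactants: 2 3-methyl-4-[(trans-2-phenylcyclohexyl)oxy]pyridine
Product: 4 methyl 5-methyl-4-[(trans-2-phenylcyclohexyl)oxy]-2H-pyridine-1-carboxylate, via N-acylpyridinium chloride 3 (not isolated)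
Conditions: ClCO2Me, THF, −78 °C; then NaBH4, MeOH, −78 °C; cold NaHCO3 work-up, used at once
Reagents that add atoms: methyl chloroformate, COC(=O)Cl
Why: Fowler-type reduction of the N-acylpyridinium salt; C4 is blocked by the alkoxy group and hydride adds at C6, away from the 3-methyl group, giving the 4-alkoxy-1,2-dihydropyridine (a cyclic 1-amido-3-alkoxy diene).

Step 3
Reactants: 4 methyl 5-methyl-4-[(trans-2-phenylcyclohexyl)oxy]-2H-pyridine-1-carboxylate
Product: 5 methyl (1R,6S)-7,7-dichloro-5-methyl-8-oxo-6-[(trans-2-phenylcyclohexyl)oxy]-3-azabicyclo[4.2.0]oct-4-ene-3-carboxylate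
Conditions: Cl3CCOCl, Zn–Cu, Et2O/DME, 0 °C → rt
Reagents that add atoms: trichloroacetyl chloride, ClC(Cl)(Cl)C(Cl)=O
Why: Proposed new method: auxiliary-controlled [2+2] of dichloroketene on the enol-ether bond of a 4-alkoxy-1,2-dihydropyridine; C3, the terminus of this amido-alkoxy diene, is its most nucleophilic carbon and attacks the ketene carbonyl carbon, the oxocarbenium/vinylogous N-acyliminium ion is closed at C4 by the dichloroenolate (cis-fused cyclobutanone with C=O next to the future C7a), and the phenyl group of the auxiliary shields one face of the enol ether so that C7a is set; the closest known reaction is the asymmetric dichloroketene cycloaddition to acyclic chiral (Z)-enol ethers, which has not been shown on cyclic amido-alkoxy dienes.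

Step 4
Reactants: 5 methyl (1R,6S)-7,7-dichloro-5-methyl-8-oxo-6-[(trans-2-phenylcyclohexyl)oxy]-3-azabicyclo[4.2.0]oct-4-ene-3-carboxylate
Product: 6 methyl (4aS,7aR)-5,5-dichloro-4,7-dimethyl-6-oxo-4a-[(trans-2-phenylcyclohexyl)oxy]-1,4a,5,6,7,7a-hexahydro-2H-cyclopenta[c]pyridine-2-carboxylate (both C7 epimers)
Conditions: CH3CHN2 (1.3 equiv, freshly made from N-ethyl-N-nitrosourea/KOH), Et2O, MeOH (cat.), 0 °C
Reagents that add atoms: diazoethane, CC=[N+]=[N-]
Why: Tiffeneau–Demjanov-type diazoalkane ring expansion (the key step): diazoethane adds to the strained, electron-poor C=O and the non-chlorinated α-carbon (C7a) makes the 1,2-shift with retention, while the CCl2 carbon does not migrate; this gives the cyclopentanone with C7 and its methyl in place, C7 being corrected later.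

Step 5
Reactants: 6 methyl (4aS,7aR)-5,5-dichloro-4,7-dimethyl-6-oxo-4a-[(trans-2-phenylcyclohexyl)oxy]-1,4a,5,6,7,7a-hexahydro-2H-cyclopenta[c]pyridine-2-carboxylate
Product: 7 methyl (7aS)-4,7-dimethyl-6-oxo-1,6,7,7a-tetrahydro-2H-cyclopenta[c]pyridine-2-carboxylate (both C7 epimers)
Conditions: CrCl2 (6 equiv), DMF/H2O, 0 °C → rt
Reagents that add atoms: none
Why: Cr(II) reduces both C–Cl bonds and the chromium enolate expels the β-alkoxide (reductive β-elimination, as in the chiral enol-ether cyclopentenone annulation), releasing the auxiliary and leaving a dienone whose only fixed stereocentre is C7a.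

Step 6
Reactants: 7 methyl (7aS)-4,7-dimethyl-6-oxo-1,6,7,7a-tetrahydro-2H-cyclopenta[c]pyridine-2-carboxylate
Product: 9 methyl (4R,4aS,7S,7aR)-4,7-dimethyl-6-oxooctahydro-2H-cyclopenta[c]pyridine-2-carboxylate, via C7 epimer 8 (not isolated)
Conditions: H2 (5 bar), 10% Pd/C, EtOAc, rt; filter; then NaOMe (0.2 equiv), MeOH, rt
Reagents that add atoms: none
Why: Heterogeneous syn-hydrogenation from the convex face (the face of H7a) gives the cis ring fusion at C4a and then delivers H to C4 of the cis-fused enecarbamate from the same face, so H4, H4a and H7a are all cis; NaOMe then equilibrates the ketone α-centre C7 to the more stable epimer with the methyl trans to C1.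

Step 7
Reactants: 9 methyl (4R,4aS,7S,7aR)-4,7-dimethyl-6-oxooctahydro-2H-cyclopenta[c]pyridine-2-carboxylate
Product: 11 (4R,4aS,6S,7S,7aR)-2,4,7-trimethyloctahydro-1H-cyclopenta[c]pyridin-6-ol, via hydroxy carbamate 10 (not isolated)
Conditions: LiAlH4 (4 equiv), THF, 0 °C, then reflux
Reagents that add atoms: none
Why: Hydride reduction: LiAlH4 attacks the cyclopentanone from the convex face, cis to the C7 methyl (as small hydrides do with 2-methylcyclopentanones), giving the (6S) alcohol, and on heating reduces the methyl carbamate to N-methyl.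

Step 8
Reactants: 11 (4R,4aS,6S,7S,7aR)-2,4,7-trimethyloctahydro-1H-cyclopenta[c]pyridin-6-ol; 12 methacrylic acid
Product: 13 (4R,4aS,6R,7S,7aR)-2,4,7-trimethyloctahydro-1H-cyclopenta[c]pyridin-6-yl 2-methylprop-2-enoate
Conditions: PPh3, DIAD, THF, 0 °C → rt
Reagents that add atoms: none
Why: Mitsunobu esterification; the (6S)-oxyphosphonium is displaced by methacrylate with SN2 inversion, giving the (6R) ester with oxygen cis to the C7 methyl.

Step 9
Reactants: 14 methyl (2E)-but-2-enoate; 15 but-3-en-1-ylmagnesium bromide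
Product: 16 methyl (3S)-3-methylhept-6-enoate
Conditions: CuBr·SMe2 (5 mol %), Josiphos (6 mol %, enantiomer giving S), t-BuOMe, −75 °C; NH4Cl
Reagents that add atoms: none
Why: Copper/Josiphos-catalysed asymmetric conjugate addition of a Grignard reagent to an α,β-unsaturated ester; the ligand enantiomer decides the face and sets the (S) methyl centre.

Step 10
Reactants: 16 methyl (3S)-3-methylhept-6-enoate
Product: 17 (3S)-3-methylhept-6-en-1-ol
Conditions: LiAlH4, Et2O, 0 °C
Reagents that add atoms: none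
Why: Hydride reduction of the ester to the primary alcohol; the stereocentre and the terminal alkene are untouched.

Step 11
Reactants: 13 (4R,4aS,6R,7S,7aR)-2,4,7-trimethyloctahydro-1H-cyclopenta[c]pyridin-6-yl 2-methylprop-2-enoate; 17 (3S)-3-methylhept-6-en-1-ol
Product: 18 (4R,4aS,6R,7S,7aR)-2,4,7-trimethyloctahydro-1H-cyclopenta[c]pyridin-6-yl (2E,6S)-8-hydroxy-2,6-dimethyloct-2-enoate
Conditions: TsOH·H2O (1.05 equiv), Hoveyda–Grubbs II (5 mol %), 17 (3 equiv), CH2Cl2, 40 °C; NaHCO3 work-up
Reagents that add atoms: none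
Why: Olefin cross-metathesis of a terminal alkene (in excess; its homodimer re-enters) with the methacrylate; the amine is masked as its tosylate salt, the free alcohol is tolerated, and the trisubstituted enoate forms as the favoured (E) isomer.

**Compound list**
1 | 4-chloro-3-methylpyridine | Cc1cnccc1Cl | starting material
2 | 3-methyl-4-[(trans-2-phenylcyclohexyl)oxy]pyridine (one enantiomer; auxiliary stereocentres left unspecified in the SMILES throughout) | Cc1cnccc1OC2CCCCC2c2ccccc2 | intermediate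
3 | 1-(methoxycarbonyl)-3-methyl-4-[(trans-2-phenylcyclohexyl)oxy]pyridin-1-ium chloride | COC(=O)[n+]1ccc(OC2CCCCC2c2ccccc2)c(C)c1.[Cl-] | intermediate (not isolated)
4 | methyl 5-methyl-4-[(trans-2-phenylcyclohexyl)oxy]-2H-pyridine-1-carboxylate | COC(=O)N1CC=C(OC2CCCCC2c2ccccc2)C(C)=C1 | intermediate
5 | methyl (1R,6S)-7,7-dichloro-5-methyl-8-oxo-6-[(trans-2-phenylcyclohexyl)oxy]-3-azabicyclo[4.2.0]oct-4-ene-3-carboxylate | COC(=O)N1C[C@H]2C(=O)C(Cl)(Cl)[C@@]2(OC3CCCCC3c3ccccc3)C(C)=C1 | intermediate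
6 | methyl (4aS,7aR)-5,5-dichloro-4,7-dimethyl-6-oxo-4a-[(trans-2-phenylcyclohexyl)oxy]-1,4a,5,6,7,7a-hexahydro-2H-cyclopenta[c]pyridine-2-carboxylate (both C7 epimers) | COC(=O)N1C[C@H]2C(C)C(=O)C(Cl)(Cl)[C@@]2(OC3CCCCC3c3ccccc3)C(C)=C1 | intermediate
7 | methyl (7aS)-4,7-dimethyl-6-oxo-1,6,7,7a-tetrahydro-2H-cyclopenta[c]pyridine-2-carboxylate (both C7 epimers) | O=C1C=C2C(C)=CN(C(=O)OC)C[C@H]2C1C | intermediate
8 | methyl (4R,4aS,7R,7aR)-4,7-dimethyl-6-oxooctahydro-2H-cyclopenta[c]pyridine-2-carboxylate | O=C1C[C@@H]2[C@@H](CN(C(=O)OC)C[C@@H]2C)[C@H]1C | intermediate (not isolated)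
9 | methyl (4R,4aS,7S,7aR)-4,7-dimethyl-6-oxooctahydro-2H-cyclopenta[c]pyridine-2-carboxylate | O=C1C[C@@H]2[C@@H](CN(C(=O)OC)C[C@@H]2C)[C@@H]1C | intermediate
10 | methyl (4R,4aS,6S,7S,7aR)-6-hydroxy-4,7-dimethyloctahydro-2H-cyclopenta[c]pyridine-2-carboxylate | O[C@H]1C[C@@H]2[C@@H](CN(C(=O)OC)C[C@@H]2C)[C@@H]1C | intermediate (not isolated)
11 | (4R,4aS,6S,7S,7aR)-2,4,7-trimethyloctahydro-1H-cyclopenta[c]pyridin-6-ol | O[C@H]1C[C@@H]2[C@@H](CN(C)C[C@@H]2C)[C@@H]1C | intermediate
12 | 2-methylprop-2-enoic acid (methacrylic acid) | CC(=C)C(=O)O | starting material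
13 | (4R,4aS,6R,7S,7aR)-2,4,7-trimethyloctahydro-1H-cyclopenta[c]pyridin-6-yl 2-methylprop-2-enoate | CC(=C)C(=O)O[C@@H]1C[C@@H]2[C@@H](CN(C)C[C@@H]2C)[C@@H]1C | intermediate
14 | methyl (2E)-but-2-enoate | C/C=C/C(=O)OC | starting material
15 | but-3-en-1-ylmagnesium bromide | C=CCC[Mg]Br | starting material
16 | methyl (3S)-3-methylhept-6-enoate | C=CCC[C@H](C)CC(=O)OC | intermediate
17 | (3S)-3-methylhept-6-en-1-ol | C=CCC[C@H](C)CCO | intermediate
18 | (4R,4aS,6R,7S,7aR)-2,4,7-trimethyloctahydro-1H-cyclopenta[c]pyridin-6-yl (2E,6S)-8-hydroxy-2,6-dimethyloct-2-enoate | C/C(=C\CC[C@H](C)CCO)C(=O)O[C@@H]1C[C@@H]2[C@@H](CN(C)C[C@@H]2C)[C@@H]1C | target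

**Step count and risks**
Total: 11 steps. Longest linear sequence: 9 (steps 1–8, then 11). The three steps most likely to fail are 2, 3 and 11; step 3 is the proposed new one.

Step 2 (hydride may also add at C2 next to the methyl group, and 4 is an acid-labile dienol ether). The fallback sets out from 2 and comes back at 4. Neutral 2 is dearomatised by Rh-catalysed 1,2-hydroboration ([Rh(cod)Cl]2/PCy3, HBpin), which is sterically controlled and puts hydride on the unhindered C6. This gives 5-methyl-4-[(trans-2-phenylcyclohexyl)oxy]-1-(4,4,5,5-tetramethyl-1,3,2-dioxaborolan-2-yl)-1,2-dihydropyridine F1. Methyl chloroformate added to the same flask exchanges boron for the carbamate and gives 4.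

Step 3 (the new step: the auxiliary may give little face selectivity on this cyclic diene). The fallback sets out from 1 and comes back at 11. It gives up asymmetric induction and uses an achiral enol ether followed by classical resolution:
- NaOMe in MeOH converts 1 into 4-methoxy-3-methylpyridine F2.
- ClCO2Me/NaBH4 gives methyl 4-methoxy-5-methyl-2H-pyridine-1-carboxylate F3.
- Dichloroketene gives the racemic cis-fused cycloadduct F4.
- Diazoethane gives the racemic ring-expanded dichloroketone F5.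
- CrCl2 gives the racemic dienone F6.
- Hydrogenation and equilibration as in step 6 give the racemic ketone F7.
- LiAlH4 gives the racemic amino alcohol F8.
- Crystallisation with one enantiomer of mandelic acid (whichever gives the less soluble salt of the wanted enantiomer) gives the mandelate salt of 11 F9; NaOH then frees 11.

Step 11 (a hindered methacrylate carrying an amine is a poor metathesis partner). The fallback sets out from 17, uses 11 instead of 13, and comes back at 18:
- TBSCl/imidazole gives tert-butyl(dimethyl){[(3S)-3-methylhept-6-en-1-yl]oxy}silane F10.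
- Cross-metathesis with excess methyl methacrylate (Grubbs II) gives methyl (2E,6S)-8-{[tert-butyl(dimethyl)silyl]oxy}-2,6-dimethyloct-2-enoate F11.
- LiOH gives (2E,6S)-8-{[tert-butyl(dimethyl)silyl]oxy}-2,6-dimethyloct-2-enoic acid F12.
- Mitsunobu coupling with 11 (PPh3, DIAD) gives the silyl-protected ester F13.
- TBAF gives 18.

Further compounds
F1 | step 2 | 5-methyl-4-[(trans-2-phenylcyclohexyl)oxy]-1-(4,4,5,5-tetramethyl-1,3,2-dioxaborolan-2-yl)-1,2-dihydropyridine | CC1(C)OB(OC1(C)C)N1CC=C(OC2CCCCC2c2ccccc2)C(C)=C1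
F2 | step 3 | 4-methoxy-3-methylpyridine | COc1ccncc1C
F3 | step 3 | methyl 4-methoxy-5-methyl-2H-pyridine-1-carboxylate | COC(=O)N1CC=C(OC)C(C)=C1
F4 | step 3 | racemic methyl (1R*,6S*)-7,7-dichloro-6-methoxy-5-methyl-8-oxo-3-azabicyclo[4.2.0]oct-4-ene-3-carboxylate | COC(=O)N1CC2C(=O)C(Cl)(Cl)C2(OC)C(C)=C1
F5 | step 3 | racemic methyl (4aS*,7aR*)-5,5-dichloro-4a-methoxy-4,7-dimethyl-6-oxo-1,4a,5,6,7,7a-hexahydro-2H-cyclopenta[c]pyridine-2-carboxylate | COC(=O)N1CC2C(C)C(=O)C(Cl)(Cl)C2(OC)C(C)=C1
F6 | step 3 | racemic methyl 4,7-dimethyl-6-oxo-1,6,7,7a-tetrahydro-2H-cyclopenta[c]pyridine-2-carboxylate | O=C1C=C2C(C)=CN(C(=O)OC)CC2C1C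
F7 | step 3 | racemic methyl (4R*,4aS*,7S*,7aR*)-4,7-dimethyl-6-oxooctahydro-2H-cyclopenta[c]pyridine-2-carboxylate | O=C1CC2C(CN(C(=O)OC)CC2C)C1C
F8 | step 3 | racemic (4R*,4aS*,6S*,7S*,7aR*)-2,4,7-trimethyloctahydro-1H-cyclopenta[c]pyridin-6-ol | OC1CC2C(CN(C)CC2C)C1C
F9 | step 3 | (4R,4aS,6S,7S,7aR)-2,4,7-trimethyloctahydro-1H-cyclopenta[c]pyridin-6-ol mandelate (one diastereomer; the acid's stereocentre left unspecified in the SMILES) | O[C@H]1C[C@@H]2[C@@H](CN(C)C[C@@H]2C)[C@@H]1C.OC(C(=O)O)c1ccccc1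
F10 | step 11 | tert-butyl(dimethyl){[(3S)-3-methylhept-6-en-1-yl]oxy}silane | C=CCC[C@H](C)CCO[Si](C)(C)C(C)(C)C
F11 | step 11 | methyl (2E,6S)-8-{[tert-butyl(dimethyl)silyl]oxy}-2,6-dimethyloct-2-enoate | COC(=O)/C(C)=C/CC[C@H](C)CCO[Si](C)(C)C(C)(C)C
F12 | step 11 | (2E,6S)-8-{[tert-butyl(dimethyl)silyl]oxy}-2,6-dimethyloct-2-enoic acid | OC(=O)/C(C)=C/CC[C@H](C)CCO[Si](C)(C)C(C)(C)C
F13 | step 11 | (4R,4aS,6R,7S,7aR)-2,4,7-trimethyloctahydro-1H-cyclopenta[c]pyridin-6-yl (2E,6S)-8-{[tert-butyl(dimethyl)silyl]oxy}-2,6-dimethyloct-2-enoate | C/C(=C\CC[C@H](C)CCO[Si](C)(C)C(C)(C)C)C(=O)O[C@@H]1C[C@@H]2[C@@H](CN(C)C[C@@H]2C)[C@@H]1C
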